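**Plan**

1. Numbering: decalin C1–C10 (ring A = C1–C5, C10; ring B = C5–C10), C11 on C9, chain C12–C17 with CO2H on C17. The acid is traced back to a primary alcohol; the diene is cut at C14–C15 (alkenylalane + E-vinyl iodide, Pd(PPh3)4) and the chain at C11–C12 (allylic bromide + propargyl anion).
2. Ring B is cut at C6–C7 and C9–C10 at once. The allyl unit C6–C5=C10 of ring A (β-cyclogeranyl cation) is electrophilic at C6 and, once C5 is protonated, at C10; it matches the C7/C9 bis-nucleophile of an acetoacetate bis-silyl dienol ether (formal [3+3]). The C8 ketone is the handle for the C8 methyl and the C8=C9 alkene.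
3. Forward: ring A is bought (β-cyclocitral); ring B arises in step 6; enol phosphate/Me2CuLi gives the tetrasubstituted alkene; the chain is joined at C11–C12 (step 11) and C14–C15 (step 15); oxidation to the acid is last.
4. Stereochemistry: H-5/CH3-10 trans from the chair closure in step 6, absolute sense from an 8-phenylmenthyl ester (recovered in step 9); C17 from methyl (S)-3-hydroxy-2-methylpropanoate; 13E from syn-carboalumination; 15E from Takai olefination.

Key step: step 6

Assumption: 8-phenylmenthyl means (1R,2S,5R)-5-methyl-2-(2-phenylpropan-2-yl)cyclohexyl; its sense of induction in step 6 is taken to favour the (4aS,8aS) series, and the two diastereomers are separable in any case.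

Step 1
Reactants: 1 β-cyclocitral (2,6,6-trimethylcyclohex-1-ene-1-carbaldehyde)
Product: 2 β-cyclogeraniol [(2,6,6-trimethylcyclohex-1-en-1-yl)methanol]
Conditions: NaBH4, MeOH, 0 °C
Reagents that add atoms: none
Why: Borohydride 1,2-reduction of the hindered enal should give the primary allylic alcohol without touching the tetrasubstituted alkene; no stereocentre is formed.

Step 2
Reactants: 2 β-cyclogeraniol
Product: 3 β-cyclogeranyl acetate [(2,6,6-trimethylcyclohex-1-en-1-yl)methyl acetate]
Conditions: Ac2O, pyridine, DMAP (cat.), CH2Cl2, rt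
Reagents that add atoms: acetic anhydride CC(=O)OC(C)=O
Why: DMAP-catalysed acetylation installs a stable leaving group that a strong Lewis acid can ionise to the allyl cation.

Step 3
Reactants: 4 (–)-8-phenylmenthol [(1R,2S,5R)-5-methyl-2-(2-phenylpropan-2-yl)cyclohexan-1-ol]; 5 2,2,6-trimethyl-4H-1,3-dioxin-4-one
Product: 6 (1R,2S,5R)-8-phenylmenthyl 3-oxobutanoate
Conditions: xylene, 140 °C, acetone distilled off
Reagents that add atoms: none
Why: Thermal retro-[4+2] of the dioxinone releases acetylketene, which the secondary alcohol traps (acetoacetylation); the auxiliary stereocentres are untouched.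

Step 4
Reactants: 6 (1R,2S,5R)-8-phenylmenthyl 3-oxobutanoate
Product: 7 (1R,2S,5R)-8-phenylmenthyl 3-(trimethylsilyloxy)but-2-enoate (E/Z mixture)
Conditions: Me3SiCl, Et3N, hexane, rt
Reagents that add atoms: chlorotrimethylsilane C[Si](C)(C)Cl
Why: O-silylation of the enolised β-keto ester gives the silyl enol ether (standard first stage of bis-silyl dienol ether formation).

Step 5
Reactants: 7 (1R,2S,5R)-8-phenylmenthyl 3-(trimethylsilyloxy)but-2-enoate
Product: 8 1-[(1R,2S,5R)-8-phenylmenthyloxy]-1,3-bis(trimethylsilyloxy)buta-1,3-diene (ketene acetal geometry mixed)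
Conditions: LiN(i-Pr)2, Me3SiCl, THF, –78 °C to rt; used crude
Reagents that add atoms: chlorotrimethylsilane C[Si](C)(C)Cl
Why: γ-Deprotonation and O-silylation (silyl ketene acetal formation) give the 1,3-bis-silyl dienol ether, whose terminal CH2 (C7) is the most nucleophilic carbon and whose central CH (C9) is the second nucleophilic site.

Step 6
Reactants: 3 β-cyclogeranyl acetate; 8 1-[(1R,2S,5R)-8-phenylmenthyloxy]-1,3-bis(trimethylsilyloxy)buta-1,3-diene
Product: 10 (1R,2S,5R)-8-phenylmenthyl (1R,4aS,8aS)-5,5,8a-trimethyl-2-oxodecahydronaphthalene-1-carboxylate, via monocyclic β-keto ester 9 (not isolated)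
Conditions: SnCl4 (2 equiv), CH2Cl2, –78 °C; then i-PrOH (1 equiv), –78 to 0 °C; aqueous NaHCO3; chromatography (diastereomers separated)
Reagents that add atoms: none
Why: Proposed new method: SnCl4 ionises acetate 3 to the β-cyclogeranyl cation, which is captured at its CH2 terminus (C6) by the terminal carbon (C7) of dienol ether 8 in a vinylogous Mukaiyama-type SN1 alkylation; after protodesilylation by 2-propanol the SnCl4-chelated enol of 9 hands its proton to C5 of the tetrasubstituted ring alkene and C9 then traps the tertiary C10 cation. The closest known reaction types are the Lewis acid-mediated formal [3+3] cyclisation of 1,3-bis-silyl enol ethers with 1,3-dielectrophiles and the SnCl4-promoted olefin cyclisation of δ,ε-unsaturated β-keto esters, here merged so that the allyl cation C6–C5–C10 serves as the 1,3-dielectrophile. Ring B closes in a 6-endo-trig (enolendo) cation–olefin mode through a chair transition state. That chair, with the C6–C7 tether equatorial on ring A and the C10 methyl axial, should set H-5 trans to CH3-10, the C9 ester should settle equatorial (this centre is erased in step 7), and the absolute sense at C5/C10 should follow from the 8-phenylmenthyl group, whose phenyl ring covers one face of the planar tin chelate so that C9 bonds to C10 from the open face, the minor diastereomer being removed by chromatography. The step needs γ- over α-attack of the acetoacetate unit (secured by the bis-silyl dienol ether), attack at the CH2 rather than the tertiary terminus of the allyl cation (steric bias of the flanking gem-dimethyl and methyl groups), six- over five-membered spiro closure and C- over O-alkylation (chair geometry and chelation of the β-dicarbonyl by tin).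

Step 7
Reactants: 10 (1R,2S,5R)-8-phenylmenthyl (1R,4aS,8aS)-5,5,8a-trimethyl-2-oxodecahydronaphthalene-1-carboxylate
Product: 11 (1R,2S,5R)-8-phenylmenthyl (4aS,8aS)-2-[(diethoxyphosphoryl)oxy]-5,5,8a-trimethyl-3,4,4a,5,6,7,8,8a-octahydronaphthalene-1-carboxylate
Conditions: NaH, ClP(O)(OEt)2, THF, 0 °C
Reagents that add atoms: diethyl chlorophosphate CCOP(=O)(Cl)OCC
Why: The sodium enolate of the β-keto ester is O-phosphorylated at the ketone oxygen (enol phosphate formation), which fixes the double bond at C8=C9.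

Step 8
Reactants: 11 enol phosphate
Product: 12 (1R,2S,5R)-8-phenylmenthyl (4aS,8aS)-2,5,5,8a-tetramethyl-3,4,4a,5,6,7,8,8a-octahydronaphthalene-1-carboxylate (8-phenylmenthyl drim-8-en-11-oate)
Conditions: Me2CuLi (3 equiv), Et2O, –78 to –45 °C
Reagents that add atoms: lithium dimethylcuprate [Li+].C[Cu-]C
Why: Addition–elimination of the cuprate on the β-phosphoryloxy enoate (enol phosphate–cuprate coupling) should place the C8 methyl and leave the tetrasubstituted C8=C9 alkene regiospecifically.

Step 9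
Reactants: 12 8-phenylmenthyl drim-8-en-11-oate
Product: 13 [(4aS,8aS)-2,5,5,8a-tetramethyl-3,4,4a,5,6,7,8,8a-octahydronaphthalen-1-yl]methanol (drim-8-en-11-ol)
Conditions: LiAlH4, Et2O, 0 °C to reflux; auxiliary alcohol 4 recovered
Reagents that add atoms: none
Why: Hydride reduction of the hindered, twisted enoate should give the allylic alcohol by 1,2-reduction and release the auxiliary for re-use.

Step 10
Reactants: 13 drim-8-en-11-ol
Product: 14 (4aS,8aS)-1-(bromomethyl)-2,5,5,8a-tetramethyl-3,4,4a,5,6,7,8,8a-octahydronaphthalene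
Conditions: PBr3 (0.4 equiv), pyridine (cat.), Et2O, –10 °C; used at once
Reagents that add atoms: phosphorus tribromide BrP(Br)Br
Why: SN2 bromination through the phosphite ester should give the primary allylic bromide, the regioisomer that keeps the tetrasubstituted alkene.

Step 11
Reactants: 14 allylic bromide; 15 1-(trimethylsilyl)propyne
Product: 18 (4aS,8aS)-1-(but-3-yn-1-yl)-2,5,5,8a-tetramethyl-3,4,4a,5,6,7,8,8a-octahydronaphthalene, via 3-lithio-1-(trimethylsilyl)propyne 16 (not isolated), via silylalkyne 17 (not isolated)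
Conditions: 15, n-BuLi, THF, –78 to 0 °C; 14, –78 to 0 °C; then MeOH, K2CO3, rt
Reagents that add atoms: none
Why: Propargylic lithiation, SN2 alkylation by the primary allylic bromide (C11–C12 bond; the silyl group directs attack to the propargylic carbon) and methanolytic C–Si cleavage should give the terminal alkyne.

Step 12
Reactants: 19 methyl (S)-3-hydroxy-2-methylpropanoate
Product: 20 methyl (S)-3-[(tert-butyldimethylsilyl)oxy]-2-methylpropanoate
Conditions: t-BuMe2SiCl, imidazole, DMF, rt
Reagents that add atoms: tert-butyldimethylsilyl chloride CC(C)(C)[Si](C)(C)Cl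
Why: Silyl ether protection of the primary alcohol, which later becomes the carboxyl carbon; the stereocentre is untouched.

Step 13
Reactants: 20 silyl ether ester
Product: 21 (S)-3-[(tert-butyldimethylsilyl)oxy]-2-methylpropanal
Conditions: i-Bu2AlH (1.05 equiv), CH2Cl2, –78 °C; MeOH quench; used crude at once
Reagents that add atoms: none
Why: Half-reduction of the ester through the tetrahedral aluminium hemiacetal, stable at low temperature, should give the aldehyde, and immediate use protects the α-stereocentre.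

Step 14
Reactants: 21 (S)-aldehyde
Product: 22 tert-butyl{[(2R,3E)-4-iodo-2-methylbut-3-en-1-yl]oxy}dimethylsilane
Conditions: CrCl2 (6 equiv), CHI3 (2 equiv), THF, 0 °C to rt
Reagents that add atoms: iodoform IC(I)I
Why: Takai olefination through the geminal dichromium reagent should give the E-vinyl iodide (C15=C16) under non-basic conditions that spare the adjacent stereocentre (the descriptor changes to R only by priority).

Step 15
Reactants: 18 terminal alkyne; 22 (2R,3E)-vinyl iodide
Product: 24 tert-butyl{[(2R,3E,5E)-2,6-dimethyl-8-((4aS,8aS)-2,5,5,8a-tetramethyl-3,4,4a,5,6,7,8,8a-octahydronaphthalen-1-yl)octa-3,5-dien-1-yl]oxy}dimethylsilane, via alkenylalane 23 (not isolated)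
Conditions: AlMe3 (2.5 equiv), Cp2ZrCl2 (0.3 equiv), CH2Cl2, rt; then 22, Pd(PPh3)4 (5 mol %), ZnCl2 (1 equiv), THF, rt
Reagents that add atoms: trimethylaluminium C[Al](C)C
Why: Cp2ZrCl2-catalysed syn-carboalumination (Negishi) puts the methyl on C13 and sets the 13E alkene, and the Pd(PPh3)4/ZnCl2-mediated cross-coupling with the E-vinyl iodide (Negishi coupling) forms C14–C15 with retention at both alkenes.

Step 16
Reactants: 24 silyl ether
Product: 25 (2R,3E,5E)-2,6-dimethyl-8-[(4aS,8aS)-2,5,5,8a-tetramethyl-3,4,4a,5,6,7,8,8a-octahydronaphthalen-1-yl]octa-3,5-dien-1-ol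
Conditions: Bu4NF, THF, 0 °C to rt
Reagents that add atoms: none
Why: Fluoride cleavage of the silyl ether frees the primary alcohol without affecting the diene or the C17 centre.

Step 17
Reactants: 25 dienol
Product: 27 (2R,3E,5E)-2,6-dimethyl-8-[(4aS,8aS)-2,5,5,8a-tetramethyl-3,4,4a,5,6,7,8,8a-octahydronaphthalen-1-yl]octa-3,5-dienoic acid (target), via dienal 26 (not isolated)
Conditions: Dess–Martin periodinane, NaHCO3, CH2Cl2, 0 °C; then NaClO2, NaH2PO4, 2-methyl-2-butene, t-BuOH/H2O, 0 °C
Reagents that add atoms: sodium chlorite [Na+].[O-]Cl=O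
Why: Buffered Dess–Martin oxidation followed at once by Pinnick oxidation with an alkene scavenger should give the acid under non-basic conditions that keep the C17 centre and leave the diene out of conjugation.

**Compound list**

1 | β-cyclocitral (2,6,6-trimethylcyclohex-1-ene-1-carbaldehyde) | CC1=C(C=O)C(C)(C)CCC1 | starting material
2 | β-cyclogeraniol | CC1=C(CO)C(C)(C)CCC1 | intermediate
3 | β-cyclogeranyl acetate | CC1=C(COC(C)=O)C(C)(C)CCC1 | intermediate
4 | (–)-8-phenylmenthol, (1R,2S,5R)-5-methyl-2-(2-phenylpropan-2-yl)cyclohexan-1-ol | O[C@@H]1C[C@H](C)CC[C@H]1C(C)(C)c2ccccc2 | starting material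
5 | 2,2,6-trimethyl-4H-1,3-dioxin-4-one | CC1=CC(=O)OC(C)(C)O1 | starting material
6 | (1R,2S,5R)-8-phenylmenthyl 3-oxobutanoate | CC(=O)CC(=O)O[C@@H]1C[C@H](C)CC[C@H]1C(C)(C)c2ccccc2 | intermediate
7 | (1R,2S,5R)-8-phenylmenthyl 3-(trimethylsilyloxy)but-2-enoate (E/Z mixture) | CC(O[Si](C)(C)C)=CC(=O)O[C@@H]1C[C@H](C)CC[C@H]1C(C)(C)c2ccccc2 | intermediate
8 | 1-[(1R,2S,5R)-8-phenylmenthyloxy]-1,3-bis(trimethylsilyloxy)buta-1,3-diene | C=C(O[Si](C)(C)C)C=C(O[Si](C)(C)C)O[C@@H]1C[C@H](C)CC[C@H]1C(C)(C)c2ccccc2 | intermediate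
9 | (1R,2S,5R)-8-phenylmenthyl 3-oxo-5-(2,6,6-trimethylcyclohex-1-en-1-yl)pentanoate (formed as its SnCl4 chelate) | CC1=C(CCC(=O)CC(=O)O[C@@H]2C[C@H](C)CC[C@H]2C(C)(C)c3ccccc3)C(C)(C)CCC1 | intermediate
10 | (1R,2S,5R)-8-phenylmenthyl (1R,4aS,8aS)-5,5,8a-trimethyl-2-oxodecahydronaphthalene-1-carboxylate (trans-fused, ester equatorial) | O=C1[C@H](C(=O)O[C@@H]3C[C@H](C)CC[C@H]3C(C)(C)c4ccccc4)[C@@]2(C)CCCC(C)(C)[C@@H]2CC1 | intermediate
11 | (1R,2S,5R)-8-phenylmenthyl (4aS,8aS)-2-[(diethoxyphosphoryl)oxy]-5,5,8a-trimethyl-3,4,4a,5,6,7,8,8a-octahydronaphthalene-1-carboxylate | CCOP(=O)(OCC)OC1=C(C(=O)O[C@@H]3C[C@H](C)CC[C@H]3C(C)(C)c4ccccc4)[C@@]2(C)CCCC(C)(C)[C@@H]2CC1 | intermediate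
12 | (1R,2S,5R)-8-phenylmenthyl (4aS,8aS)-2,5,5,8a-tetramethyl-3,4,4a,5,6,7,8,8a-octahydronaphthalene-1-carboxylate | CC1=C(C(=O)O[C@@H]3C[C@H](C)CC[C@H]3C(C)(C)c4ccccc4)[C@@]2(C)CCCC(C)(C)[C@@H]2CC1 | intermediate
13 | [(4aS,8aS)-2,5,5,8a-tetramethyl-3,4,4a,5,6,7,8,8a-octahydronaphthalen-1-yl]methanol (drim-8-en-11-ol) | CC1=C(CO)[C@@]2(C)CCCC(C)(C)[C@@H]2CC1 | intermediate
14 | (4aS,8aS)-1-(bromomethyl)-2,5,5,8a-tetramethyl-3,4,4a,5,6,7,8,8a-octahydronaphthalene | CC1=C(CBr)[C@@]2(C)CCCC(C)(C)[C@@H]2CC1 | intermediate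
15 | 1-(trimethylsilyl)propyne | CC#C[Si](C)(C)C | starting material
16 | 3-lithio-1-(trimethylsilyl)propyne | [Li]CC#C[Si](C)(C)C | intermediate
17 | trimethyl{4-[(4aS,8aS)-2,5,5,8a-tetramethyl-3,4,4a,5,6,7,8,8a-octahydronaphthalen-1-yl]but-1-yn-1-yl}silane | CC1=C(CCC#C[Si](C)(C)C)[C@@]2(C)CCCC(C)(C)[C@@H]2CC1 | intermediate
18 | (4aS,8aS)-1-(but-3-yn-1-yl)-2,5,5,8a-tetramethyl-3,4,4a,5,6,7,8,8a-octahydronaphthalene | CC1=C(CCC#C)[C@@]2(C)CCCC(C)(C)[C@@H]2CC1 | intermediate
19 | methyl (S)-3-hydroxy-2-methylpropanoate | COC(=O)[C@@H](C)CO | starting material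
20 | methyl (S)-3-[(tert-butyldimethylsilyl)oxy]-2-methylpropanoate | COC(=O)[C@@H](C)CO[Si](C)(C)C(C)(C)C | intermediate
21 | (S)-3-[(tert-butyldimethylsilyl)oxy]-2-methylpropanal | O=C[C@@H](C)CO[Si](C)(C)C(C)(C)C | intermediate
22 | tert-butyl{[(2R,3E)-4-iodo-2-methylbut-3-en-1-yl]oxy}dimethylsilane | I/C=C/[C@@H](C)CO[Si](C)(C)C(C)(C)C | intermediate
23 | dimethyl{(1E)-2-methyl-4-[(4aS,8aS)-2,5,5,8a-tetramethyl-3,4,4a,5,6,7,8,8a-octahydronaphthalen-1-yl]but-1-en-1-yl}alumane | CC1=C(CC/C(C)=C/[Al](C)C)[C@@]2(C)CCCC(C)(C)[C@@H]2CC1 | intermediate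
24 | tert-butyldimethylsilyl ether of dienol 25 | CC1=C(CC/C(C)=C/C=C/[C@@H](C)CO[Si](C)(C)C(C)(C)C)[C@@]2(C)CCCC(C)(C)[C@@H]2CC1 | intermediate
25 | (2R,3E,5E)-2,6-dimethyl-8-[(4aS,8aS)-2,5,5,8a-tetramethyl-3,4,4a,5,6,7,8,8a-octahydronaphthalen-1-yl]octa-3,5-dien-1-ol | CC1=C(CC/C(C)=C/C=C/[C@@H](C)CO)[C@@]2(C)CCCC(C)(C)[C@@H]2CC1 | intermediate
26 | (2R,3E,5E)-2,6-dimethyl-8-[(4aS,8aS)-2,5,5,8a-tetramethyl-3,4,4a,5,6,7,8,8a-octahydronaphthalen-1-yl]octa-3,5-dienal | CC1=C(CC/C(C)=C/C=C/[C@@H](C)C=O)[C@@]2(C)CCCC(C)(C)[C@@H]2CC1 | intermediate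
27 | (2R,3E,5E)-2,6-dimethyl-8-[(4aS,8aS)-2,5,5,8a-tetramethyl-3,4,4a,5,6,7,8,8a-octahydronaphthalen-1-yl]octa-3,5-dienoic acid | CC1=C(CC/C(C)=C/C=C/[C@@H](C)C(=O)O)[C@@]2(C)CCCC(C)(C)[C@@H]2CC1 | target

**Step count**

Total: 17 steps. Longest linear sequence: 12 steps (steps 3–11, then 15–17).

**Steps most likely to fail**

Step 6 (proposed new method). The allyl cation may be lost by proton elimination to a ring diene before C–C bond formation. The dienol ether may be desilylated early, so that attack comes from the α-carbon. Closure may also go through oxygen or with poor facial discrimination by the auxiliary. The fallback sets out from 2 and 6, uses known chemistry only and returns at 10. Alcohol 2 is converted with PBr3 into β-cyclogeranyl bromide F1. Ester 6 is deprotonated twice (NaH, then n-BuLi, THF, 0 °C) to the sodium lithium dianion of 6 F2, which is alkylated at its terminal carbon by F1 to give 9, now isolated. Compound 9 is then cyclised with SnCl4 in CH2Cl2 (the known olefin cyclisation of unsaturated β-keto esters), and the (4aS,8aS) diastereomer of 10 is separated as in the main route.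

Step 17. Enolisation of the α-branched β,γ-unsaturated aldehyde during the oxidation would scramble C17 and draw the diene into conjugation. The fallback sets out from 22 (with alkenylalane 23 made from 18 as in step 15) and returns at 27. Iodide 22 is desilylated (Bu4NF) to (2R,3E)-4-iodo-2-methylbut-3-en-1-ol F3 and oxidised (CrO3, H2SO4, acetone, 0 °C; Jones oxidation) to (2R,3E)-4-iodo-2-methylbut-3-enoic acid F4. The optical purity of F4 can be checked and raised by salt crystallisation before the core is committed. F4 is turned with one equivalent of AlMe3 into dimethylaluminium (2R,3E)-4-iodo-2-methylbut-3-enoate F5, which is coupled with 23 under the Pd(PPh3)4/ZnCl2 conditions of step 15. Acidic work-up should give 27 directly, with no late oxidation.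

Step 11. E2 elimination, SN2′ attack or ionisation of the hindered allylic bromide may compete with SN2 at C11. The fallback sets out from 13 and returns at 18; it makes the C12–C13 bond on an unhindered, non-allylic carbon instead of C11–C12. Alcohol 13 is oxidised (MnO2, CH2Cl2) to (4aS,8aS)-2,5,5,8a-tetramethyl-3,4,4a,5,6,7,8,8a-octahydronaphthalene-1-carbaldehyde F6. Wittig methylenation (Ph3P=CH2, THF) gives (4aS,8aS)-1-ethenyl-2,5,5,8a-tetramethyl-3,4,4a,5,6,7,8,8a-octahydronaphthalene F7. Hydroboration at the terminal carbon (9-BBN; then H2O2, NaOH) gives 2-[(4aS,8aS)-2,5,5,8a-tetramethyl-3,4,4a,5,6,7,8,8a-octahydronaphthalen-1-yl]ethan-1-ol F8. I2, PPh3 and imidazole convert F8 into (4aS,8aS)-1-(2-iodoethyl)-2,5,5,8a-tetramethyl-3,4,4a,5,6,7,8,8a-octahydronaphthalene F9. Displacement with LiC≡CH·H2NCH2CH2NH2 in DMSO then gives 18.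

Further compounds
F1 | step 6 | β-cyclogeranyl bromide [2-(bromomethyl)-1,3,3-trimethylcyclohex-1-ene] | CC1=C(CBr)C(C)(C)CCC1
F2 | step 6 | sodium lithium dianion of (1R,2S,5R)-8-phenylmenthyl 3-oxobutanoate | [Na+].[Li+].[CH2-]C(=O)[CH-]C(=O)O[C@@H]1C[C@H](C)CC[C@H]1C(C)(C)c2ccccc2
F3 | step 17 | (2R,3E)-4-iodo-2-methylbut-3-en-1-ol | I/C=C/[C@@H](C)CO
F4 | step 17 | (2R,3E)-4-iodo-2-methylbut-3-enoic acid | I/C=C/[C@@H](C)C(=O)O
F5 | step 17 | dimethylaluminium (2R,3E)-4-iodo-2-methylbut-3-enoate | I/C=C/[C@@H](C)C(=O)O[Al](C)C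
F6 | step 11 | (4aS,8aS)-2,5,5,8a-tetramethyl-3,4,4a,5,6,7,8,8a-octahydronaphthalene-1-carbaldehyde | CC1=C(C=O)[C@@]2(C)CCCC(C)(C)[C@@H]2CC1
F7 | step 11 | (4aS,8aS)-1-ethenyl-2,5,5,8a-tetramethyl-3,4,4a,5,6,7,8,8a-octahydronaphthalene | CC1=C(C=C)[C@@]2(C)CCCC(C)(C)[C@@H]2CC1
F8 | step 11 | 2-[(4aS,8aS)-2,5,5,8a-tetramethyl-3,4,4a,5,6,7,8,8a-octahydronaphthalen-1-yl]ethan-1-ol | CC1=C(CCO)[C@@]2(C)CCCC(C)(C)[C@@H]2CC1
F9 | step 11 | (4aS,8aS)-1-(2-iodoethyl)-2,5,5,8a-tetramethyl-3,4,4a,5,6,7,8,8a-octahydronaphthalene | CC1=C(CCI)[C@@]2(C)CCCC(C)(C)[C@@H]2CC1
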